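**Retrosynthetic overview**
- The feruloyl ester on the propanol oxygen and the p-coumaroyl ester on C9–O are removed last, leaving O-silyl ferulic acid, O-silyl p-coumaric acid and a core with C9–OH masked as a benzyl ether and the propanol as a TBS ether.
- The strategy rests on the dihydrofuran ring (O1, C2, C3, C3a, C7a): C3 is benzylic and ortho to O1, so O1–C7a–C3a–C3 is the four-atom unit of an ortho-quinone methide. C9 is attached to C3 as a carbanion at the aldehyde stage, and C2 with its aryl group arrives as a one-carbon sulfonium ylide.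
- Bonds C3–C9, C2–C3 and O1–C2 are made in one flask from an O-Boc salicylaldehyde, benzyloxymethyllithium and a C2-symmetric benzylsulfonium salt. This (4+1) annulation closes the only ring that has to be built (both benzene rings are bought) and sets C2 and C3.
- The aldehyde comes from dihydroconiferyl alcohol, the sulfonium salt from vanillin and (2S,5S)-hexane-2,5-diol, and the lithium reagent from tributyltin hydride and benzyl chloromethyl ether.

Key step: step 11

Remark: TBS = tert-butyldimethylsilyl, Boc = tert-butoxycarbonyl; ring atoms are numbered O1, C2, C3, C3a, C4–C7, C7a, and C9 is the CH2O carbon on C3. The target is (2R,3S), trans.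
Remark: the (2R,5R)-thiolane is assumed to deliver 2R after the invertive ring closure, by analogy with its sense in benzylidene transfer to aldehydes; if the sense is opposite, the (2S,5S)-thiolane from (2R,5R)-hexane-2,5-diol is used in the same steps.
Remark: dihydroconiferyl alcohol is taken as a purchased compound; it is otherwise the hydroboration–oxidation product of eugenol.

Step 1
Reactants: 1 dihydroconiferyl alcohol [4-(3-hydroxypropyl)-2-methoxyphenol]
Product: 2 4-[3-(TBSO)propyl]-2-methoxyphenol
Conditions: TBSCl (1.05 equiv), imidazole (1.2 equiv), CH2Cl2, 0 °C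
Reagents that add atoms: tert-butyldimethylsilyl chloride, CC(C)(C)[Si](C)(C)Cl
Why: Chemoselective O-silylation, in which one equivalent of silyl chloride should take the unhindered primary alcohol ahead of the guaiacol OH that is flanked by and hydrogen-bonded to the methoxy group.

Step 2
Reactants: 2 4-[3-(TBSO)propyl]-2-methoxyphenol
Product: 3 2-hydroxy-3-methoxy-5-[3-(TBSO)propyl]benzaldehyde
Conditions: MgCl2, Et3N, (CH2O)n, MeCN, reflux; cold aq. citric acid work-up
Reagents that add atoms: paraformaldehyde (as formaldehyde), C=O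
Why: Magnesium-mediated ortho-formylation (Casnati–Skattebøl), in which the magnesium phenoxide directs formaldehyde to the only free ortho carbon and a second formaldehyde oxidises the benzylic alkoxide by hydride transfer, the basic medium sparing the silyl ether.

Step 3
Reactants: 3 2-hydroxy-3-methoxy-5-[3-(TBSO)propyl]benzaldehyde
Product: 4 2-(tert-butoxycarbonyloxy)-3-methoxy-5-[3-(TBSO)propyl]benzaldehyde
Conditions: Boc2O, DMAP (cat.), i-Pr2NEt, CH2Cl2, 0 °C to rt
Reagents that add atoms: di-tert-butyl dicarbonate, CC(C)(C)OC(=O)OC(=O)OC(C)(C)C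
Why: DMAP-catalysed O-acylation of the phenol gives the aryl tert-butyl carbonate that later acts as the transferable leaving group, without touching aldehyde or silyl ether.

Step 4
Reactants: 5 (2S,5S)-hexane-2,5-diol
Product: 6 (2S,5S)-hexane-2,5-diyl dimethanesulfonate
Conditions: MsCl, Et3N, CH2Cl2, 0 °C
Reagents that add atoms: methanesulfonyl chloride, CS(=O)(=O)Cl
Why: Mesylation takes place at oxygen, so both C–O bonds and both S configurations are kept.

Step 5
Reactants: 6 (2S,5S)-hexane-2,5-diyl dimethanesulfonate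
Product: 7 (2R,5R)-2,5-dimethylthiolane
Conditions: Na2S·9H2O, DMSO, rt; distillation
Reagents that add atoms: sodium sulfide, [Na+].[Na+].[S-2]
Why: Double SN2 thioetherification, the second displacement a 5-exo-tet closure, inverts both carbons and should give the C2-symmetric (2R,5R)-thiolane.

Step 6
Reactants: 8 vanillin
Product: 9 4-(TBSO)-3-methoxybenzaldehyde
Conditions: TBSCl, imidazole, CH2Cl2, rt
Reagents that add atoms: tert-butyldimethylsilyl chloride, CC(C)(C)[Si](C)(C)Cl
Why: Imidazole-mediated silylation masks the phenol as an aryl TBS ether that tolerates ylide chemistry and is removed with fluoride at the end.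

Step 7
Reactants: 9 4-(TBSO)-3-methoxybenzaldehyde
Product: 10 [4-(TBSO)-3-methoxyphenyl]methanol
Conditions: NaBH4, THF/MeOH, 0 °C
Reagents that add atoms: none
Why: Borohydride reduction of the aromatic aldehyde to the benzylic alcohol is fast at 0 °C and should spare the aryl silyl ether.

Step 8
Reactants: 10 [4-(TBSO)-3-methoxyphenyl]methanol
Product: 11 4-(TBSO)-3-methoxybenzyl bromide
Conditions: CBr4, PPh3, CH2Cl2, 0 °C; used without storage
Reagents that add atoms: carbon tetrabromide, BrC(Br)(Br)Br
Why: Appel bromination converts the benzylic alcohol into the bromide under neutral conditions that keep the aryl silyl ether.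

Step 9
Reactants: 11 4-(TBSO)-3-methoxybenzyl bromide, 7 (2R,5R)-2,5-dimethylthiolane
Product: 12 (2R,5R)-1-[4-(TBSO)-3-methoxybenzyl]-2,5-dimethylthiolan-1-ium tetrafluoroborate
Conditions: AgBF4, CH2Cl2, 0 °C to rt, dark; precipitation from Et2O
Reagents that add atoms: silver tetrafluoroborate, [Ag+].F[B-](F)(F)F
Why: S-Alkylation of the thiolane by the benzylic bromide is driven by precipitation of silver bromide, and because the two sulfur lone pairs are homotopic in the C2-symmetric thiolane a single sulfonium salt should form.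

Step 10
Reactants: 13 tributyltin hydride, 14 benzyl chloromethyl ether
Product: 16 [(benzyloxy)methyl]tributylstannane, via tributylstannyllithium 15 (not isolated)
Conditions: LDA, THF, 0 °C; then 14, −78 °C to rt
Reagents that add atoms: none
Why: Deprotonation of the tin hydride gives the stannyl anion, which displaces chloride from the chloromethyl ether by SN2 to give the α-alkoxymethylstannane.

Step 11
Reactants: 4 2-(tert-butoxycarbonyloxy)-3-methoxy-5-[3-(TBSO)propyl]benzaldehyde, 16 [(benzyloxy)methyl]tributylstannane, 12 (2R,5R)-1-[4-(TBSO)-3-methoxybenzyl]-2,5-dimethylthiolan-1-ium tetrafluoroborate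
Product: 23 (2R,3S)-3-[(benzyloxy)methyl]-2-[4-(TBSO)-3-methoxyphenyl]-7-methoxy-5-[3-(TBSO)propyl]-2,3-dihydrobenzofuran (trans), via benzyloxymethyllithium 17 (not isolated), via sulfonium benzylide 18 (not isolated), via lithium alkoxide adduct 19 (not isolated), via Boc-shifted lithium phenoxide 20 (not isolated), via E ortho-quinone methide 21 (not isolated), via sulfonium phenoxide betaine 22 (not isolated)
Conditions: 16, n-BuLi, THF, −78 °C; 4, −78 °C; ylide from 12 (LiHMDS, THF, −78 °C) added by cannula; MgBr2·OEt2, −78 to −20 °C; H2O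
Reagents that add atoms: none
Why: Proposed new method: tin–lithium exchange gives 17, which adds to the aldehyde of 4 (bond C3–C9); alkoxide 19 takes over the Boc group from the neighbouring aryl oxygen through a six-membered transition state to give phenoxide 20, MgBr2 then promotes loss of tert-butyl carbonate to release the E ortho-quinone methide 21, ylide 18 adds to its exocyclic carbon with rearomatisation (bond C2–C3), and the phenoxide of betaine 22 displaces the thiolane (bond O1–C2). The closest known reaction types are the organometal-triggered generation of ortho-quinone methides from O-Boc salicylaldehydes and the (4+1) annulation of ortho-quinone methides with sulfonium ylides to trans-2,3-dihydrobenzofurans, and what is new is their merger in one flask with an α-alkoxymethyllithium and a chiral benzylide. The dihydrofuran ring closes by a 5-exo-tet SN2 O-alkylation with inversion at C2. C2 is controlled by the C2-symmetric (2R,5R)-thiolane, whose methyl groups leave one face of the benzylide open in the conjugate addition, and C3 follows from C2 because the addition proceeds through the staggered approach that keeps the aryl group and the CH2OBn arm apart, the syn betaine also closing more slowly through an eclipsed transition state, so the trans ring results. The step needs 1,2-addition of 17 to the aldehyde rather than to the carbonate, capture of 21 by the ylide ahead of its tautomerisation to the styryl enol ether, and facial selection in the C2–C3 bond formation; the first is secured by the far higher electrophilicity of the aldehyde at −78 °C, the second by releasing 21 cold and only once the ylide is in the flask so that it never accumulates, the third by the sulfur auxiliary.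

Step 12
Reactants: 23 (2R,3S)-3-[(benzyloxy)methyl]-2-[4-(TBSO)-3-methoxyphenyl]-7-methoxy-5-[3-(TBSO)propyl]-2,3-dihydrobenzofuran
Product: 24 (2R,3S)-3-(hydroxymethyl)-2-[4-(TBSO)-3-methoxyphenyl]-7-methoxy-5-[3-(TBSO)propyl]-2,3-dihydrobenzofuran
Conditions: H2 (1 atm), 10% Pd/C, EtOAc, rt
Reagents that add atoms: none
Why: Palladium-catalysed hydrogenolysis of the primary benzyl ether in a neutral aprotic solvent should free C9–OH before any cinnamate is present, the silyl ethers being inert and the secondary, ring-constrained benzylic C2–O1 bond being cleaved much more slowly, so that C2 and C3 are untouched.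

Step 13
Reactants: 25 p-coumaric acid
Product: 27 (E)-3-[4-(TBSO)phenyl]acrylic acid, via bis-TBS p-coumaric acid 26 (not isolated)
Conditions: TBSCl (2.3 equiv), imidazole, DMF, rt; then AcOH, THF/H2O, rt
Reagents that add atoms: tert-butyldimethylsilyl chloride, CC(C)(C)[Si](C)(C)Cl
Why: Silylation of phenol and carboxylic acid followed by mild hydrolysis, which cleaves only the very labile silyl ester, should give the phenol-protected acid in one flask.

Step 14
Reactants: 24 (2R,3S)-3-(hydroxymethyl)-2-[4-(TBSO)-3-methoxyphenyl]-7-methoxy-5-[3-(TBSO)propyl]-2,3-dihydrobenzofuran, 27 (E)-3-[4-(TBSO)phenyl]acrylic acid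
Product: 28 C9 (E)-4-(TBSO)cinnamate of 24
Conditions: DCC, DMAP (cat.), CH2Cl2, 0 °C to rt
Reagents that add atoms: none
Why: Steglich esterification (carbodiimide activation, DMAP acyl transfer) acylates the only free hydroxyl group, the primary C9–OH, under neutral conditions that do not touch C2 or C3.

Step 15
Reactants: 28 C9 (E)-4-(TBSO)cinnamate of 24
Product: 29 (2R,3S)-5-(3-hydroxypropyl) alcohol with C9 (E)-4-(TBSO)cinnamate and aryl TBS ether intact
Conditions: CSA (0.1 equiv), MeOH/CH2Cl2 1:1, 0 °C
Reagents that add atoms: none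
Why: Acid-catalysed methanolysis is far faster for a primary alkyl TBS ether than for aryl TBS ethers, so brief treatment at 0 °C should release only the propanol and leave the ester and the ring C2–O1 bond alone.

Step 16
Reactants: 30 ferulic acid
Product: 32 (E)-3-[4-(TBSO)-3-methoxyphenyl]acrylic acid, via bis-TBS ferulic acid 31 (not isolated)
Conditions: TBSCl (2.3 equiv), imidazole, DMF, rt; then AcOH, THF/H2O, rt
Reagents that add atoms: tert-butyldimethylsilyl chloride, CC(C)(C)[Si](C)(C)Cl
Why: The same bis-silylation and selective silyl ester hydrolysis as in step 13 should give the phenol-protected acid.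

Step 17
Reactants: 29 (2R,3S)-5-(3-hydroxypropyl) alcohol, 32 (E)-3-[4-(TBSO)-3-methoxyphenyl]acrylic acid
Product: 33 tris-O-TBS boehmenan X
Conditions: DCC, DMAP (cat.), CH2Cl2, 0 °C to rt
Reagents that add atoms: none
Why: Steglich esterification of the only free hydroxyl group, the primary propanol, completes the diester under neutral conditions.

Step 18
Reactants: 33 tris-O-TBS boehmenan X
Product: 34 (+)-boehmenan X
Conditions: TBAF (3.3 equiv), AcOH (3.3 equiv), THF, 0 °C
Reagents that add atoms: none
Why: Fluoride-induced cleavage of the three aryl silyl ethers, buffered with acetic acid so that no free phenoxide cleaves or transfers a cinnamate or opens the ring at C2 through a para-quinone methide, should give the target with C2 and C3 unchanged.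

**Compound list**
1 | dihydroconiferyl alcohol, 4-(3-hydroxypropyl)-2-methoxyphenol | COc1cc(CCCO)ccc1O | starting material
2 | 4-[3-(tert-butyldimethylsilyloxy)propyl]-2-methoxyphenol | COc1cc(CCCO[Si](C)(C)C(C)(C)C)ccc1O | intermediate
3 | 2-hydroxy-3-methoxy-5-[3-(tert-butyldimethylsilyloxy)propyl]benzaldehyde | COc1cc(CCCO[Si](C)(C)C(C)(C)C)cc(C=O)c1O | intermediate
4 | 2-(tert-butoxycarbonyloxy)-3-methoxy-5-[3-(tert-butyldimethylsilyloxy)propyl]benzaldehyde | CC(C)(C)[Si](C)(C)OCCCc1cc(OC)c(OC(=O)OC(C)(C)C)c(C=O)c1 | intermediate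
5 | (2S,5S)-hexane-2,5-diol | C[C@H](O)CC[C@H](C)O | starting material
6 | (2S,5S)-hexane-2,5-diyl dimethanesulfonate | C[C@H](OS(C)(=O)=O)CC[C@H](C)OS(C)(=O)=O | intermediate
7 | (2R,5R)-2,5-dimethylthiolane | C[C@@H]1CC[C@@H](C)S1 | intermediate
8 | vanillin | COc1cc(C=O)ccc1O | starting material
9 | 4-(tert-butyldimethylsilyloxy)-3-methoxybenzaldehyde | COc1cc(C=O)ccc1O[Si](C)(C)C(C)(C)C | intermediate
10 | [4-(tert-butyldimethylsilyloxy)-3-methoxyphenyl]methanol | COc1cc(CO)ccc1O[Si](C)(C)C(C)(C)C | intermediate
11 | 4-(tert-butyldimethylsilyloxy)-3-methoxybenzyl bromide | COc1cc(CBr)ccc1O[Si](C)(C)C(C)(C)C | intermediate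
12 | (2R,5R)-1-[4-(tert-butyldimethylsilyloxy)-3-methoxybenzyl]-2,5-dimethylthiolan-1-ium tetrafluoroborate | C[C@@H]1CC[C@@H](C)[S+]1Cc1ccc(O[Si](C)(C)C(C)(C)C)c(OC)c1.F[B-](F)(F)F | intermediate
13 | tributyltin hydride | CCCC[SnH](CCCC)CCCC | starting material
14 | benzyl chloromethyl ether | ClCOCc1ccccc1 | starting material
15 | tributylstannyllithium | [Li][Sn](CCCC)(CCCC)CCCC | intermediate
16 | [(benzyloxy)methyl]tributylstannane | CCCC[Sn](CCCC)(CCCC)COCc1ccccc1 | intermediate
17 | benzyloxymethyllithium | [Li]COCc1ccccc1 | intermediate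
18 | (2R,5R)-2,5-dimethylthiolanium 4-(tert-butyldimethylsilyloxy)-3-methoxybenzylide | C[C@@H]1CC[C@@H](C)[S+]1[CH-]c1ccc(O[Si](C)(C)C(C)(C)C)c(OC)c1 | intermediate
19 | lithium 2-(benzyloxy)-1-[2-(tert-butoxycarbonyloxy)-3-methoxy-5-(3-silyloxypropyl)phenyl]ethoxide (both C3 epimers) | CC(C)(C)[Si](C)(C)OCCCc1cc(OC)c(OC(=O)OC(C)(C)C)c(C(O[Li])COCc2ccccc2)c1 | intermediate
20 | lithium 2-[2-(benzyloxy)-1-(tert-butoxycarbonyloxy)ethyl]-6-methoxy-4-(3-silyloxypropyl)phenoxide | CC(C)(C)[Si](C)(C)OCCCc1cc(OC)c(O[Li])c(C(COCc2ccccc2)OC(=O)OC(C)(C)C)c1 | intermediate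
21 | (E)-6-[2-(benzyloxy)ethylidene]-2-methoxy-4-[3-(tert-butyldimethylsilyloxy)propyl]cyclohexa-2,4-dien-1-one | O=C1C(OC)=CC(CCCO[Si](C)(C)C(C)(C)C)=C/C1=C\COCc1ccccc1 | intermediate
22 | anti sulfonium phenoxide betaine (C2–C3 bond formed, O1–C2 not yet) | [O-]c1c(OC)cc(CCCO[Si](C)(C)C(C)(C)C)cc1[C@@H](COCc1ccccc1)[C@@H](c1ccc(O[Si](C)(C)C(C)(C)C)c(OC)c1)[S+]1[C@H](C)CC[C@H]1C | intermediate
23 | (2R,3S)-3-[(benzyloxy)methyl]-2-[4-(tert-butyldimethylsilyloxy)-3-methoxyphenyl]-7-methoxy-5-[3-(tert-butyldimethylsilyloxy)propyl]-2,3-dihydrobenzofuran | CC(C)(C)[Si](C)(C)OCCCc1cc(OC)c2c(c1)[C@@H](COCc1ccccc1)[C@H](c1ccc(O[Si](C)(C)C(C)(C)C)c(OC)c1)O2 | intermediate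
24 | (2R,3S)-3-(hydroxymethyl)-2-[4-(tert-butyldimethylsilyloxy)-3-methoxyphenyl]-7-methoxy-5-[3-(tert-butyldimethylsilyloxy)propyl]-2,3-dihydrobenzofuran | CC(C)(C)[Si](C)(C)OCCCc1cc(OC)c2c(c1)[C@@H](CO)[C@H](c1ccc(O[Si](C)(C)C(C)(C)C)c(OC)c1)O2 | intermediate
25 | p-coumaric acid | O=C(O)/C=C/c1ccc(O)cc1 | starting material
26 | tert-butyldimethylsilyl (E)-3-[4-(tert-butyldimethylsilyloxy)phenyl]acrylate | CC(C)(C)[Si](C)(C)OC(=O)/C=C/c1ccc(O[Si](C)(C)C(C)(C)C)cc1 | intermediate
27 | (E)-3-[4-(tert-butyldimethylsilyloxy)phenyl]acrylic acid | O=C(O)/C=C/c1ccc(O[Si](C)(C)C(C)(C)C)cc1 | intermediate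
28 | C9 (E)-4-(silyloxy)cinnamate of 24, bis-aryl-TBS, propanol TBS ether | CC(C)(C)[Si](C)(C)OCCCc1cc(OC)c2c(c1)[C@@H](COC(=O)/C=C/c1ccc(O[Si](C)(C)C(C)(C)C)cc1)[C@H](c1ccc(O[Si](C)(C)C(C)(C)C)c(OC)c1)O2 | intermediate
29 | (2R,3S)-5-(3-hydroxypropyl) alcohol, C9 (E)-4-(silyloxy)cinnamate, aryl TBS ether | OCCCc1cc(OC)c2c(c1)[C@@H](COC(=O)/C=C/c1ccc(O[Si](C)(C)C(C)(C)C)cc1)[C@H](c1ccc(O[Si](C)(C)C(C)(C)C)c(OC)c1)O2 | intermediate
30 | ferulic acid | COc1cc(/C=C/C(=O)O)ccc1O | starting material
31 | tert-butyldimethylsilyl (E)-3-[4-(tert-butyldimethylsilyloxy)-3-methoxyphenyl]acrylate | COc1cc(/C=C/C(=O)O[Si](C)(C)C(C)(C)C)ccc1O[Si](C)(C)C(C)(C)C | intermediate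
32 | (E)-3-[4-(tert-butyldimethylsilyloxy)-3-methoxyphenyl]acrylic acid | COc1cc(/C=C/C(=O)O)ccc1O[Si](C)(C)C(C)(C)C | intermediate
33 | tris-O-TBS boehmenan X | COc1cc(/C=C/C(=O)OCCCc2cc(OC)c3c(c2)[C@@H](COC(=O)/C=C/c2ccc(O[Si](C)(C)C(C)(C)C)cc2)[C@H](c2ccc(O[Si](C)(C)C(C)(C)C)c(OC)c2)O3)ccc1O[Si](C)(C)C(C)(C)C | intermediate
34 | (+)-boehmenan X | COc1cc(/C=C/C(=O)OCCCc2cc(OC)c3c(c2)[C@@H](COC(=O)/C=C/c2ccc(O)cc2)[C@H](c2ccc(O)c(OC)c2)O3)ccc1O | target

**Step count**
- Total: 18 steps.
- Longest linear sequence: 10 steps, from vanillin (steps 6, 7, 8, 9, 11, 12, 14, 15, 17, 18).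

**Steps most likely to fail**

Step 11 (proposed new method). Three processes may defeat it.
- The quinone methide 21 may isomerise to the 2-hydroxystyryl enol ether before the ylide captures it.
- The ylide or 17 may be acylated by the carbonate.
- The thiolane may discriminate the ylide faces poorly, or the electron-rich benzylic sulfonium of 22 may ionise before closure, so that the C2 information is lost and the syn betaine leaks into the enantiomeric trans product.

The fallback uses known rhodium carbenoid C–H insertion, sets out from phenol 2 and bromide 11, and returns at alcohol 24. Ortho-iodination of 2 (NIS, CH2Cl2, 0 °C) gives 2-iodo-6-methoxy-4-[3-(TBSO)propyl]phenol F1. Williamson etherification of F1 with 11 (K2CO3, DMF) gives the aryl benzyl ether F2. Palladium-catalysed coupling of the aryl iodide with ethyl diazoacetate (Pd(PPh3)4, Et3N, Bu4NBr, MeCN) gives the aryl diazoacetate F3. Intramolecular insertion of the rhodium carbenoid into the benzylic O–CH2 bond, with Rh2(S-PTTL)4 or its antipode chosen to give 2R (toluene, −60 °C), gives the cis-2,3-dihydrobenzofuran ethyl ester F4, in which the catalyst sets C2. Equilibration at C3 with DBU in toluene, an aprotic base that keeps the aryl silyl ether, gives the trans ethyl ester F5. LiBH4 reduction of the ester then gives 24 directly, so step 12 is bypassed as well.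

Step 12. The ring C2–O1 bond is itself a benzylic aryl ether and may be hydrogenolysed along with the O-benzyl group, or traces of thiolane may poison the catalyst and stall the debenzylation. The fallback sets out from 4 and 12 and returns at 24, carrying the C9 oxygen as a p-methoxybenzyl ether that is removed oxidatively. Tributyl(iodomethyl)stannane and 4-methoxybenzyl alcohol (NaH, THF/DMF) give [(4-methoxybenzyloxy)methyl]tributylstannane F6. F6 replaces 16 in the cascade of step 11 to give the PMB ether analogue of 23, F7. DDQ in CH2Cl2/pH 7 buffer at 0 °C cleaves the PMB group and gives 24.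

Step 2. The methoxy group next to the phenoxide may tie up magnesium so that formylation stalls, and long heating may erode the silyl ether. The fallback goes from 2 back to 3 by halogenation, metalation and formylation. Ortho-bromination of 2 (NBS, cat. i-Pr2NH, CH2Cl2, 0 °C) gives 2-bromo-6-methoxy-4-[3-(TBSO)propyl]phenol F8. Deprotonation of the phenol (NaH, THF), bromine–lithium exchange (t-BuLi, −78 °C) and a DMF quench give 3.

Further compounds
F1 | step 11 | 2-iodo-6-methoxy-4-[3-(tert-butyldimethylsilyloxy)propyl]phenol | COc1cc(CCCO[Si](C)(C)C(C)(C)C)cc(I)c1O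
F2 | step 11 | 4-(tert-butyldimethylsilyloxy)-3-methoxybenzyl ether of F1 | COc1cc(CCCO[Si](C)(C)C(C)(C)C)cc(I)c1OCc1ccc(O[Si](C)(C)C(C)(C)C)c(OC)c1
F3 | step 11 | ethyl 2-diazo-2-[2-(4-silyloxy-3-methoxybenzyloxy)-3-methoxy-5-(3-silyloxypropyl)phenyl]acetate | CCOC(=O)C(=[N+]=[N-])c1cc(CCCO[Si](C)(C)C(C)(C)C)cc(OC)c1OCc1ccc(O[Si](C)(C)C(C)(C)C)c(OC)c1
F4 | step 11 | ethyl (2R,3S)-cis-2-[4-(tert-butyldimethylsilyloxy)-3-methoxyphenyl]-7-methoxy-5-[3-(tert-butyldimethylsilyloxy)propyl]-2,3-dihydrobenzofuran-3-carboxylate | CC(C)(C)[Si](C)(C)OCCCc1cc(OC)c2c(c1)[C@H](C(=O)OCC)[C@H](c1ccc(O[Si](C)(C)C(C)(C)C)c(OC)c1)O2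
F5 | step 11 | ethyl (2R,3R)-trans-2-[4-(tert-butyldimethylsilyloxy)-3-methoxyphenyl]-7-methoxy-5-[3-(tert-butyldimethylsilyloxy)propyl]-2,3-dihydrobenzofuran-3-carboxylate | CC(C)(C)[Si](C)(C)OCCCc1cc(OC)c2c(c1)[C@@H](C(=O)OCC)[C@H](c1ccc(O[Si](C)(C)C(C)(C)C)c(OC)c1)O2
F6 | step 12 | [(4-methoxybenzyloxy)methyl]tributylstannane | CCCC[Sn](CCCC)(CCCC)COCc1ccc(OC)cc1
F7 | step 12 | (2R,3S)-3-[(4-methoxybenzyloxy)methyl]-2-[4-(tert-butyldimethylsilyloxy)-3-methoxyphenyl]-7-methoxy-5-[3-(tert-butyldimethylsilyloxy)propyl]-2,3-dihydrobenzofuran | CC(C)(C)[Si](C)(C)OCCCc1cc(OC)c2c(c1)[C@@H](COCc1ccc(OC)cc1)[C@H](c1ccc(O[Si](C)(C)C(C)(C)C)c(OC)c1)O2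
F8 | step 2 | 2-bromo-6-methoxy-4-[3-(tert-butyldimethylsilyloxy)propyl]phenol | COc1cc(CCCO[Si](C)(C)C(C)(C)C)cc(Br)c1O
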